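## Analysis of the target

The target is an ester of two terpenoid units. In the right half, cyclohexane ring A (C1, C2, C3, C4, C4a, C8a) is trans-fused to a seven-membered unsaturated lactone, ring B (C4a–C9(=O)–O10–C11–C12(CO2H)=C13–C8a). The left half is a cyclohexene (C1'–C6', C2'=C3') whose (E)-2-(hydroxymethyl)acrylic acid arm acylates the C14 oxygen on C4.

Ring A carries four contiguous stereocentres: C1 (R, isopropyl), C8a (R), C4a (R) and the quaternary carbinol C4 (S). With ring A drawn so that C1→C2→C3→C4→C4a→C8a runs clockwise and β pointing to the viewer, the isopropyl group, C13 and C14 are β and C9 and the C4 hydroxyl are α. C1/C8a are therefore cis, C8a/C4a trans, and the hydroxyl is cis to C9.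

The left ring has C1' (R) and C6' (S) cis. This pair is the mirror image of the C8a/C1 pair of ring A, so one enantiomeric series cannot supply both halves.

Ring B is a 2-(acyloxymethyl)acrylate, an allylic ester that bases, nucleophiles and zerovalent palladium open. The C4 carbinol is β to the C9 carbonyl. A free C14 hydroxyl beside a C9 ester can relactonise to a γ-lactone.

The synthesis is hard because the cis C1/C8a pair is the less stable arrangement, C4 is quaternary, and five one-carbon units at different oxidation levels must be told apart.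

The strategy rests on one feature: C1 and C8a are adjacent and cis, each bears one carbon (the isopropyl methine and C13), and C4, para to C1, is oxygenated. This is the pattern of a [4+2] adduct of a cis butenolide with a 2-oxygenated butadiene.

## Retrosynthetic reasoning

**Deprotection.** Target 48 is traced to 47, which differs only by two silyl ethers and a 2-(trimethylsilyl)ethyl ester. One fluoride treatment at the end avoids acid or base on ring B.

**Ring B.** The C12=C13 bond of 47 is cut by ring-closing metathesis to diene ester 46. The ring enforces the alkene geometry and the closure is neutral. The O10–C11 bond of 46 is cut to acid 43 and allylic bromide 45 (from 44), so the carboxyl group is alkylated and never activated next to the C4 hydroxyl.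

**Union of the halves.** The C9 acid 43 comes from primary alcohol 41. The C14–O ester bond of 41 is cut to spiro-epoxide 22 and left acid 40. Cutting here forms the ester by attack at the primary C14 without touching the C4–O bond, and the C14 oxygen is never free beside a C9 ester.

**C4.** Epoxide 22 goes back to homoallylic alcohol 21; the C9 hydroxyl must deliver the oxygen to the α face of C4. Both C=C bonds of 21 (via 20) come from the two carbonyl groups of keto aldehyde 19, itself from acetal 18.

**C9.** The C4a–C9 bond is cut to enone 15 (via 16 and 17). In 15 the C2=C3 bond blocks C3, C1 is an isopropyl methine, and C4a is the only position that a kinetic base removes. The one-carbon electrophile must add anti to the C8a substituent.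

**Regiochemistry and the isopropyl group.** Enone 15 is traced through ketal 14 to bromide 13 and on to bromo ketone 8, made from silyl enol ether 7. Oxidising 7 directly to an enone at the lactone stage would leave C1–H both α to the lactone carbonyl and γ to the enone, and a base would remove it before C4a–H. The position of the enol double bond is therefore stored as a C3 bromide. While the ketone is masked (10 to 13), the lactone carbonyl carbon becomes the isopropyl group.

**Key disconnection.** Adduct 7 is cut at C4a–C8a and C1–C2 into diene 2 and furanone 6. This forms ring A, the cis C1/C8a pair in absolute form, and places oxygen at C4.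

**Precursors.** Diene 2 comes from methyl vinyl ketone 1. Furanone 6 comes from hydroxyfuranone 4 and (−)-menthol 5, and 4 from furfural 3.

**Left acid.** Acid 40 comes from ester 39, cut at the acrylate C=C by cross-metathesis into vinyl compound 36 and acrylate 38 (from 37). Compound 36 goes back through 35, 34, 33, 32, 31 and 30 to imide 29. Imide 29 is cut at C1'–C6' and C4'–C5' into diene 26 and acryloyl imide 28 (from 27); this places the ring alkene at C2'=C3' directly. Diene 26 comes from bromide 24 (from 23) and boronate 25.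

## Alternatives that were turned down

**Alternative 1:** The disconnection is the C1'–C6' bond of the left ring. The forward key step is a ring-contracting Ireland–Claisen rearrangement in which an ester C–O bond is exchanged for that C–C bond and cis acid A1 is released.
- For it: one step gives the left ring, both of its stereocentres and the C2'=C3' position, with a carboxyl handle for the isopropyl group and no auxiliary at the ring-forming step. On that last point it is stronger than the auxiliary cycloaddition used here for the left ring.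
- Against it: the key step is spent on the simpler half. Ring A, with four contiguous stereocentres, the quaternary C4 and ring B, is left without a plan. The rearrangement also needs an enantiopure precursor with a fully substituted C–O centre and a geometrically pure alkene, and the boat and chair transition states can compete.
- Comparison: the chosen strategy puts its key step on the half where the stereochemical problem lies. It reaches an intermediate of the same type as A1 (compound 29) in one cycloaddition.

**Alternative 2:** The disconnection is O10–C11 and C12=C13. Forward, the C9 carboxylate adds to phosphonoacrylate A3, and the resulting phosphonate anion olefinates the C13 aldehyde to give A2.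
- For it: ring B closes in one pot without a metathesis catalyst and without a separate vinyl group. For ring B alone it is about two steps shorter than steps 36 and 37.
- Against it: the step creates no stereocentre and says nothing about ring A. It needs a free C9 acid and a free C13 aldehyde under base, and both flank epimerisable centres (C4a, C8a). The conjugate addition of a hindered carboxylate is reversible and competes with intermolecular olefination.
- Comparison: the chosen route closes ring B under neutral conditions with the left half already attached, and uses its key step to set C1 and C8a.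

**Alternative 3:** The disconnection is the acyl carbon of the connecting ester. Forward, a palladium-catalysed alkoxycarbonylation joins alkenyl iodide A5 to the C14 hydroxyl of diol A6 and gives A4.
- For it: it is the most convergent of the four, needs no left acid, and comes very late. In convergence it is stronger than step 33.
- Against it: A6 holds ring B, an allylic ester of the kind that zerovalent palladium ionises. Its free C14 hydroxyl sits beside the C9 ester under amine base and can relactonise. A geometrically pure trisubstituted iodide is required, and no stereocentre is formed.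
- Comparison: in the chosen route the C14–O bond is made by epoxide opening before ring B exists, so ring B meets neither palladium nor a free C14 hydroxyl.

Key step: step 4

Assumption: C3 of 8 to 13 is carried as a mixture of bromide epimers; this centre is destroyed in step 10.
Assumption: 23, 25, 27, 37, 44, the Burgess reagent and Dess–Martin periodinane are bought.

## Route

Step 1
Reactants: 1 methyl vinyl ketone
Product: 2 2-(tert-butyldimethylsilyloxy)buta-1,3-diene
Conditions: TBSOTf, Et3N, Et2O, 0 °C
Reagents that add atoms: tert-butyldimethylsilyl trifluoromethanesulfonate, CC(C)(C)[Si](C)(C)OS(=O)(=O)C(F)(F)F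
Why: Soft enolisation and O-silylation (silyl enol ether formation); the methyl group is the only enolisable position, so one diene isomer should form.

Step 2
Reactants: 3 furfural
Product: 4 5-hydroxyfuran-2(5H)-one
Conditions: O2, hν (visible), methylene blue (cat.), MeOH, 20 °C
Reagents that add atoms: dioxygen, O=O
Why: Singlet-oxygen [4+2] photooxygenation of the furan; methanolysis of the endoperoxide expels the formyl carbon as methyl formate and leaves the γ-hydroxybutenolide.

Step 3
Reactants: 4 5-hydroxyfuran-2(5H)-one, 5 (−)-menthol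
Product: 6 (5R)-5-[(1R,2S,5R)-menthyloxy]furan-2(5H)-one
Conditions: CSA (cat.), toluene, reflux, Dean–Stark; crystallisation from petroleum ether, mother liquor re-equilibrated with acid
Reagents that add atoms: none
Why: Acid-catalysed acetalisation of the pseudo-acid; the C5 epimers interconvert under acid and the (5R) epimer crystallises, so the acetal centre should be obtained in one configuration.

Step 4
Reactants: 2 2-(tert-butyldimethylsilyloxy)buta-1,3-diene, 6 (5R)-5-menthyloxyfuran-2(5H)-one
Product: 7 (3R,3aR,7aS)-5-(tert-butyldimethylsilyloxy)-3-[(1R,2S,5R)-menthyloxy]-3a,4,7,7a-tetrahydro-2-benzofuran-1(3H)-one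
Conditions: 2 (3 equiv), BHT (cat.), toluene, 110 °C, sealed vessel
Reagents that add atoms: none
Why: A thermal, concerted but asynchronous Diels–Alder reaction of normal electron demand; the closest known case is the cycloaddition of 5-menthyloxy-2(5H)-furanone with 2-siloxybuta-1,3-dienes. Ring A closes by [4+2] annulation across the butenolide C=C: the C4a–C8a and C1–C2 bonds form suprafacially on both partners, which gives the cis-fused bicyclic lactone and so the cis C1/C8a relation. The diene terminus next to the siloxy carbon has the largest HOMO coefficient and bonds to the β-carbon of the butenolide, so the siloxy carbon ends para to the carbonyl-bearing carbon (C4 relative to C1). Both new stereocentres, C1 and C8a, are controlled by the acetal centre C13: the diene approaches the face anti to the menthyloxy group, and with the (5R) acetal the lactone carbonyl carbon and C13 come to lie on the β face, as the target requires. The diene has no terminal substituent, so endo or exo approach creates no further stereocentre. The step needs facial and regiochemical selectivity; the acetal substituent secures the first and the 2-siloxy donor the second. The silyl enol ether of 7 records the C3=C4 position for step 5.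

Step 5
Reactants: 7 cycloadduct
Product: 8 (3R,3aR,7aS)-6-bromo-3-[(1R,2S,5R)-menthyloxy]hexahydro-2-benzofuran-1,5-dione (bromine on C3 of the target numbering)
Conditions: N-bromosuccinimide, NaHCO3, THF, −78 → 0 °C
Reagents that add atoms: N-bromosuccinimide, O=C1CCC(=O)N1Br
Why: Electrophilic α-bromination of a silyl enol ether puts bromine only on C3, the enol carbon; the regiochemistry of the cycloadduct is thus stored in a group that survives acid and Grignard reagents.

Step 6
Reactants: 8 bromo ketone lactone
Product: 10 methyl 5-bromo-2-(dimethoxymethyl)-4,4-dimethoxycyclohexane-1-carboxylate (1,2-cis), via carboxylic acid 9 (not isolated)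
Conditions: HC(OMe)3, MeOH, TsOH (cat.), 25 → 45 °C
Reagents that add atoms: methanol, CO; trimethyl orthoformate, COC(OC)OC
Why: Acid-catalysed transacetalisation opens the acylal to the C13 dimethyl acetal and the C1 acid, which the orthoformate esterifies, while the α-bromo ketone is ketalised; C1 and C8a are not enolised and menthol is recovered.

Step 7
Reactants: 10 bromo ketal ester
Product: 11 2-[5-bromo-2-(dimethoxymethyl)-4,4-dimethoxycyclohexyl]propan-2-ol (1,2-cis)
Conditions: MeMgBr (4 equiv), THF, 0 °C
Reagents that add atoms: methylmagnesium bromide, C[Mg]Br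
Why: Double Grignard addition to the ester gives the dimethyl carbinol; ketal, acetal and the secondary bromide are inert to MeMgBr at this temperature.

Step 8
Reactants: 11 tertiary alcohol
Product: 12 4-bromo-1-(dimethoxymethyl)-5,5-dimethoxy-2-(prop-1-en-2-yl)cyclohexane (1,2-cis)
Conditions: Burgess reagent, toluene, 70 °C
Reagents that add atoms: none
Why: Burgess dehydration (syn elimination of the sulfamate ester); loss of one of the six methyl hydrogens is favoured over the hindered ring C1–H, so the isopropenyl isomer should predominate and C1 is not touched.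

Step 9
Reactants: 12 isopropenyl compound
Product: 13 4-bromo-1-(dimethoxymethyl)-5,5-dimethoxy-2-isopropylcyclohexane (1,2-cis)
Conditions: H2 (1 atm), RhCl(PPh3)3 (5 mol %), benzene, 25 °C
Reagents that add atoms: none
Why: Homogeneous hydrogenation with RhCl(PPh3)3 reduces the 1,1-disubstituted alkene and leaves the C–Br bond; any tetrasubstituted isopropylidene isomer stays unreduced and is separated.

Step 10
Reactants: 13 bromo ketal
Product: 14 5-(dimethoxymethyl)-3,3-dimethoxy-6-isopropylcyclohex-1-ene (5,6-cis)
Conditions: KOtBu, DMSO, 25 → 50 °C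
Reagents that add atoms: none
Why: E2 dehydrobromination of an α-bromo ketal; the ketal carbon has no hydrogen, so only the C2=C3 alkene can form.

Step 11
Reactants: 14 enone dimethyl ketal
Product: 15 5-(dimethoxymethyl)-4-isopropylcyclohex-2-en-1-one (4,5-cis)
Conditions: oxalic acid (5 % aq.) on SiO2, CH2Cl2, 0 → 25 °C
Reagents that add atoms: water, O
Why: Chemoselective acetal hydrolysis; the allylic ketal ionises far faster than the aldehyde dimethyl acetal, so the enone is freed while C13 stays protected.

Step 12
Reactants: 15 enone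
Product: 16 5-(dimethoxymethyl)-6-(hydroxymethyl)-4-isopropylcyclohex-2-en-1-one (4,5-cis, 5,6-trans; hydroxymethyl α at C4a)
Conditions: LiN(iPr)2 (1.15 equiv), THF, −78 °C; CH2O (gas, from paraformaldehyde), −78 °C; NH4Cl (aq.)
Reagents that add atoms: formaldehyde, C=O
Why: Aldol hydroxymethylation of the kinetic cross-conjugated enolate: C3 is vinylic and C1 is now an unactivated isopropyl methine, so only C4a is deprotonated. Formaldehyde adds anti to the adjacent C8a substituent, which sets C4a with C9 α; this is also the more stable epimer.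

Step 13
Reactants: 16 hydroxymethyl enone
Product: 17 6-[(tert-butyldiphenylsilyloxy)methyl]-5-(dimethoxymethyl)-4-isopropylcyclohex-2-en-1-one
Conditions: TBDPSCl, imidazole, DMF, 0 → 25 °C
Reagents that add atoms: tert-butyl(chloro)diphenylsilane, CC(C)(C)[Si](Cl)(c1ccccc1)c1ccccc1
Why: Silyl ether formation at the primary alcohol; TBDPS is chosen because it survives the acidic acetal hydrolysis of step 15.

Step 14
Reactants: 17 silyl ether enone
Product: 18 2-[(tert-butyldiphenylsilyloxy)methyl]-3-(dimethoxymethyl)-4-isopropylcyclohexan-1-one (2,3-trans, 3,4-cis)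
Conditions: H2 (1 atm), Pd/C, EtOAc, 25 °C
Reagents that add atoms: none
Why: Catalytic hydrogenation of the enone C2=C3 bond, whose blocking role is over; ketone, acetal and silyl ether are not affected.

Step 15
Reactants: 18 keto acetal
Product: 19 2-[(tert-butyldiphenylsilyloxy)methyl]-6-isopropyl-3-oxocyclohexane-1-carbaldehyde (1,2-trans, 1,6-cis)
Conditions: TFA, H2O, CHCl3, 0 °C
Reagents that add atoms: water, O
Why: Acid hydrolysis of the dimethyl acetal to the C13 aldehyde; short, cold exposure should keep the α-centres C8a and C4a from epimerising.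

Step 16
Reactants: 19 keto aldehyde
Product: 20 tert-butyl[(6-ethenyl-5-isopropyl-2-methylidenecyclohexyl)methoxy]diphenylsilane (1,6-trans, 5,6-cis)
Conditions: Ph3PCH3Br (4 equiv), KOtBu (3.8 equiv), THF, 0 °C; 19 at −78 → 40 °C
Reagents that add atoms: methyltriphenylphosphonium bromide, C[P+](c1ccccc1)(c1ccccc1)c1ccccc1.[Br-]
Why: Double Wittig methylenation: the aldehyde reacts in the cold to the C13 vinyl group, the hindered ketone on warming to the exocyclic C4=C14 alkene; no stereocentre is formed.

Step 17
Reactants: 20 silyl ether diene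
Product: 21 (6-ethenyl-5-isopropyl-2-methylidenecyclohexyl)methanol (1,6-trans, 5,6-cis)
Conditions: TBAF, THF, 25 °C
Reagents that add atoms: none
Why: Fluoride cleavage of the silyl ether frees the C9 hydroxyl that directs the next step.

Step 18
Reactants: 21 homoallylic alcohol
Product: 22 (5-ethenyl-6-isopropyl-1-oxaspiro[2.5]octan-4-yl)methanol (oxirane oxygen α on C4, cis to the 4a-hydroxymethyl group; 8a-ethenyl β, 1-isopropyl β)
Conditions: VO(acac)2 (5 mol %), tBuOOH (1.5 equiv), CH2Cl2, 0 → 25 °C
Reagents that add atoms: tert-butyl hydroperoxide, CC(C)(C)OO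
Why: Hydroxyl-directed epoxidation of a homoallylic alcohol: the vanadate ester of the C9 alcohol delivers oxygen to the face of C4 on which C9 sits (α), which sets C4. The vinyl group is monosubstituted and farther from the hydroxyl, so it should not react.

Step 19
Reactants: 23 2-bromoprop-2-en-1-ol
Product: 24 [(2-bromoprop-2-en-1-yl)oxy]tri(propan-2-yl)silane
Conditions: TIPSCl, imidazole, CH2Cl2, 25 °C
Reagents that add atoms: chlorotri(propan-2-yl)silane, CC(C)[Si](Cl)(C(C)C)C(C)C
Why: Silyl ether formation; the TIPS group is chosen to outlast the acidic removal of a TBS group in step 27.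

Step 20
Reactants: 24 vinyl bromide, 25 (E)-tert-butyldimethyl{[3-(4,4,5,5-tetramethyl-1,3,2-dioxaborolan-2-yl)prop-2-en-1-yl]oxy}silane
Product: 26 (E)-5-(tert-butyldimethylsilyloxy)-2-{[tri(propan-2-yl)silyloxy]methyl}penta-1,3-diene
Conditions: Pd(PPh3)4 (5 mol %), K3PO4, dioxane/H2O, 70 °C
Reagents that add atoms: none
Why: Suzuki–Miyaura coupling of an alkenyl bromide with an alkenylboronate proceeds with retention of the E geometry and gives the 1,3-disubstituted diene.

Step 21
Reactants: 27 (S)-4-benzyl-1,3-oxazolidin-2-one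
Product: 28 (S)-3-acryloyl-4-benzyl-1,3-oxazolidin-2-one
Conditions: MeMgBr (1.05 equiv), THF, 0 °C; acryloyl chloride, −78 → 0 °C
Reagents that add atoms: acryloyl chloride, C=CC(=O)Cl
Why: N-Acylation of the magnesium salt of the oxazolidinone; the bromomagnesium salt limits polymerisation of the acrylate.

Step 22
Reactants: 26 diene, 28 acryloyl imide
Product: 29 (S)-4-benzyl-3-{[cis-2-[(tert-butyldimethylsilyloxy)methyl]-4-{[tri(propan-2-yl)silyloxy]methyl}cyclohex-3-en-1-yl]carbonyl}-1,3-oxazolidin-2-one (acyl carbon on C6', silyloxymethyl on C1', both β)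
Conditions: Et2AlCl (1.4 equiv), CH2Cl2, −78 °C
Reagents that add atoms: none
Why: Evans auxiliary-controlled Diels–Alder reaction: the Et2AlCl-chelated s-cis imide is attacked on the face opposite the benzyl group. The 1- and 3-substituents of the diene both direct the same regiochemistry, and endo addition places the C1' substituent cis to the acyl group, which sets C1' and C6' and puts the alkene at C2'=C3'.

Step 23
Reactants: 29 imide
Product: 30 methyl cis-2-[(tert-butyldimethylsilyloxy)methyl]-4-{[tri(propan-2-yl)silyloxy]methyl}cyclohex-3-ene-1-carboxylate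
Conditions: MeOMgBr (from MeMgBr and MeOH), MeOH/CH2Cl2, 0 °C
Reagents that add atoms: methanol, CO
Why: Transesterification of the imide with bromomagnesium methoxide removes the auxiliary under weakly basic conditions that should not epimerise C6'; the oxazolidinone is recovered.

Step 24
Reactants: 30 methyl ester
Product: 31 2-{cis-2-[(tert-butyldimethylsilyloxy)methyl]-4-{[tri(propan-2-yl)silyloxy]methyl}cyclohex-3-en-1-yl}propan-2-ol
Conditions: MeMgBr (4 equiv), THF, 0 → 25 °C
Reagents that add atoms: methylmagnesium bromide, C[Mg]Br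
Why: Double Grignard addition to the ester gives the dimethyl carbinol; the silyl ethers are inert.

Step 25
Reactants: 31 tertiary alcohol
Product: 32 tert-butyldimethyl{[cis-6-(prop-1-en-2-yl)-3-{[tri(propan-2-yl)silyloxy]methyl}cyclohex-2-en-1-yl]methoxy}silane
Conditions: Burgess reagent, toluene, 60 °C
Reagents that add atoms: none
Why: Burgess dehydration as in step 8; elimination into a methyl group should predominate over loss of the ring C6'–H.

Step 26
Reactants: 32 isopropenyl compound
Product: 33 tert-butyldimethyl{[cis-6-isopropyl-3-{[tri(propan-2-yl)silyloxy]methyl}cyclohex-2-en-1-yl]methoxy}silane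
Conditions: H2 (1 atm), RhCl(PPh3)3 (5 mol %), benzene, 25 °C
Reagents that add atoms: none
Why: RhCl(PPh3)3 hydrogenates the 1,1-disubstituted alkene selectively; the trisubstituted ring alkene is left.

Step 27
Reactants: 33 bis-silyl ether
Product: 34 [cis-6-isopropyl-3-{[tri(propan-2-yl)silyloxy]methyl}cyclohex-2-en-1-yl]methanol
Conditions: CSA (0.1 equiv), MeOH/CH2Cl2, 0 °C
Reagents that add atoms: none
Why: Acid-catalysed desilylation: the primary TBS ether is cleaved much faster than the TIPS ether.

Step 28
Reactants: 34 alcohol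
Product: 35 cis-6-isopropyl-3-{[tri(propan-2-yl)silyloxy]methyl}cyclohex-2-ene-1-carbaldehyde
Conditions: Dess–Martin periodinane, NaHCO3, CH2Cl2, 0 °C; used crude
Reagents that add atoms: none
Why: Dess–Martin oxidation under buffered, neutral conditions, so the allylic α-centre C1' of the β,γ-unsaturated aldehyde is not epimerised.

Step 29
Reactants: 35 aldehyde
Product: 36 {[cis-3-ethenyl-4-isopropylcyclohex-1-en-1-yl]methoxy}tri(propan-2-yl)silane (ethenyl on C1', isopropyl on C6')
Conditions: Ph3PCH3Br, KOtBu, THF, 0 °C; 35 at −78 → 0 °C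
Reagents that add atoms: methyltriphenylphosphonium bromide, C[P+](c1ccccc1)(c1ccccc1)c1ccccc1.[Br-]
Why: Wittig methylenation; addition of the ylide to the aldehyde at low temperature should outrun enolisation.

Step 30
Reactants: 37 methyl 2-(hydroxymethyl)acrylate
Product: 38 methyl 2-[(tert-butyldimethylsilyloxy)methyl]acrylate
Conditions: TBSCl, imidazole, CH2Cl2, 0 → 25 °C
Reagents that add atoms: tert-butyl(chloro)dimethylsilane, CC(C)(C)[Si](C)(C)Cl
Why: Silyl ether formation at the primary allylic alcohol.

Step 31
Reactants: 36 vinyl compound, 38 silyloxymethyl acrylate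
Product: 39 methyl (E)-2-[(tert-butyldimethylsilyloxy)methyl]-3-[(1R,6S)-6-isopropyl-3-{[tri(propan-2-yl)silyloxy]methyl}cyclohex-2-en-1-yl]acrylate
Conditions: second-generation Hoveyda–Grubbs catalyst RuCl2(H2IMes)(=CH-C6H4-2-OiPr) (10 mol %), 38 (4 equiv), CH2Cl2, 40 °C
Reagents that add atoms: none
Why: Olefin cross-metathesis of a terminal alkene with a 1,1-disubstituted acrylate; such couplings give the trisubstituted enoate with the ester trans to the alkyl group (E), and the ring alkene is inert.

Step 32
Reactants: 39 methyl ester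
Product: 40 (E)-2-[(tert-butyldimethylsilyloxy)methyl]-3-[(1R,6S)-6-isopropyl-3-{[tri(propan-2-yl)silyloxy]methyl}cyclohex-2-en-1-yl]acrylic acid
Conditions: LiOH, THF/MeOH/H2O, 25 °C; cold dilute HCl to pH 4
Reagents that add atoms: lithium hydroxide, [Li+].[OH-]
Why: Saponification of the methyl ester; primary TBS and TIPS ethers are stable to aqueous LiOH at room temperature.

Step 33
Reactants: 22 epoxy alcohol, 40 left acid
Product: 41 [3-ethenyl-1-hydroxy-2-(hydroxymethyl)-4-isopropylcyclohexyl]methyl ester of 40 (target locants: 4-OH α, C14 ester β, 4a-CH2OH α, 8a-ethenyl β, 1-isopropyl β)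
Conditions: 40 (1.3 equiv), Cs2CO3 (0.2 equiv), DMF, 70 °C
Reagents that add atoms: none
Why: Base-catalysed ring opening of a terminal epoxide by a carboxylate (SN2 at the primary C14) forms the connecting ester and the free tertiary hydroxyl together; the C4–O bond is not broken, so the C4 configuration from step 18 is kept.

Step 34
Reactants: 41 diol ester
Product: 43 C9 carboxylic acid of 41 (2-ethenyl-6-hydroxy-3-isopropyl-6-(acyloxymethyl)cyclohexane-1-carboxylic acid), via aldehyde 42 (not isolated)
Conditions: TEMPO (0.2 equiv), PhI(OAc)2 (2.5 equiv), MeCN/H2O, 25 °C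
Reagents that add atoms: water, O
Why: TEMPO/PhI(OAc)2 oxidation takes the primary alcohol through the aldehyde hydrate to the acid; the tertiary alcohol, the trisubstituted alkenes and the silyl ethers are not attacked.

Step 35
Reactants: 44 2-(bromomethyl)acrylic acid
Product: 45 2-(trimethylsilyl)ethyl 2-(bromomethyl)acrylate
Conditions: 2-(trimethylsilyl)ethanol, DCC, DMAP (cat.), CH2Cl2, 0 °C
Reagents that add atoms: 2-(trimethylsilyl)ethanol, C[Si](C)(C)CCO
Why: Steglich esterification gives an ester that fluoride removes together with the silyl ethers.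

Step 36
Reactants: 43 acid, 45 allylic bromide
Product: 46 C9 ester of 43 with the 2-{[2-(trimethylsilyl)ethoxy]carbonyl}prop-2-en-1-yl group
Conditions: KHCO3, DMF, 0 → 25 °C
Reagents that add atoms: none
Why: O-Alkylation of the carboxylate by the reactive allylic bromide (SN2 and SN2' give the same product) forms the O10–C11 bond without activating the carboxyl group next to the C4 hydroxyl.

Step 37
Reactants: 46 diene ester
Product: 47 target as bis-silyl ether and 2-(trimethylsilyl)ethyl ester
Conditions: second-generation Grubbs catalyst RuCl2(PCy3)(H2IMes)(=CHPh) (10 mol %), toluene (2 mM), 80 °C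
Reagents that add atoms: none
Why: Ring-closing metathesis between the C13 vinyl group and the acrylate methylidene forms C12=C13 and closes the seven-membered ring B with loss of ethene; the ring fixes the alkene geometry, and the trisubstituted alkenes of the left half do not take part.

Step 38
Reactants: 47 protected target
Product: 48 CNP0361406.11 (target)
Conditions: TBAF (8 equiv), AcOH (4 equiv), THF, 0 → 25 °C
Reagents that add atoms: none
Why: Fluoride cleaves both silyl ethers and fragments the 2-(trimethylsilyl)ethyl ester to the acid, ethene and fluorotrimethylsilane; the acetic acid buffer protects the allylic lactone of ring B from base.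

## Compound list

1 | methyl vinyl ketone | CC(=O)C=C | starting material
2 | 2-(tert-butyldimethylsilyloxy)buta-1,3-diene | C=CC(=C)O[Si](C)(C)C(C)(C)C | intermediate
3 | furfural | O=Cc1ccco1 | starting material
4 | 5-hydroxyfuran-2(5H)-one (racemic) | O=C1OC(O)C=C1 | intermediate
5 | (−)-menthol, (1R,2S,5R)-2-isopropyl-5-methylcyclohexan-1-ol | CC(C)[C@@H]1CC[C@@H](C)C[C@H]1O | starting material
6 | (5R)-5-[(1R,2S,5R)-menthyloxy]furan-2(5H)-one | O=C1O[C@@H](O[C@@H]2C[C@H](C)CC[C@H]2C(C)C)C=C1 | intermediate
7 | (3R,3aR,7aS)-5-(tert-butyldimethylsilyloxy)-3-[(1R,2S,5R)-menthyloxy]-3a,4,7,7a-tetrahydro-2-benzofuran-1(3H)-one | O=C1O[C@@H](O[C@@H]3C[C@H](C)CC[C@H]3C(C)C)[C@@H]2CC(O[Si](C)(C)C(C)(C)C)=CC[C@H]12 | intermediate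
8 | (3R,3aR,7aS)-6-bromo-3-[(1R,2S,5R)-menthyloxy]hexahydro-2-benzofuran-1,5-dione (bromide epimers) | O=C1O[C@@H](O[C@@H]3C[C@H](C)CC[C@H]3C(C)C)[C@@H]2CC(=O)C(Br)C[C@H]12 | intermediate
9 | 5-bromo-2-(dimethoxymethyl)-4,4-dimethoxycyclohexane-1-carboxylic acid (1,2-cis; not isolated) | OC(=O)[C@H]1CC(Br)C(OC)(OC)C[C@H]1C(OC)OC | intermediate
10 | methyl 5-bromo-2-(dimethoxymethyl)-4,4-dimethoxycyclohexane-1-carboxylate (1,2-cis) | COC(=O)[C@H]1CC(Br)C(OC)(OC)C[C@H]1C(OC)OC | intermediate
11 | 2-[5-bromo-2-(dimethoxymethyl)-4,4-dimethoxycyclohexyl]propan-2-ol (1,2-cis) | CC(C)(O)[C@H]1CC(Br)C(OC)(OC)C[C@H]1C(OC)OC | intermediate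
12 | 4-bromo-1-(dimethoxymethyl)-5,5-dimethoxy-2-(prop-1-en-2-yl)cyclohexane (1,2-cis) | CC(=C)[C@H]1CC(Br)C(OC)(OC)C[C@H]1C(OC)OC | intermediate
13 | 4-bromo-1-(dimethoxymethyl)-5,5-dimethoxy-2-isopropylcyclohexane (1,2-cis) | CC(C)[C@H]1CC(Br)C(OC)(OC)C[C@H]1C(OC)OC | intermediate
14 | 5-(dimethoxymethyl)-3,3-dimethoxy-6-isopropylcyclohex-1-ene (5,6-cis) | CC(C)[C@H]1C=CC(OC)(OC)C[C@H]1C(OC)OC | intermediate
15 | 5-(dimethoxymethyl)-4-isopropylcyclohex-2-en-1-one (4,5-cis) | CC(C)[C@H]1C=CC(=O)C[C@H]1C(OC)OC | intermediate
16 | 5-(dimethoxymethyl)-6-(hydroxymethyl)-4-isopropylcyclohex-2-en-1-one (4,5-cis, 5,6-trans) | CC(C)[C@H]1C=CC(=O)[C@H](CO)[C@H]1C(OC)OC | intermediate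
17 | 6-[(tert-butyldiphenylsilyloxy)methyl]-5-(dimethoxymethyl)-4-isopropylcyclohex-2-en-1-one (4,5-cis, 5,6-trans) | CC(C)[C@H]1C=CC(=O)[C@H](CO[Si](c2ccccc2)(c2ccccc2)C(C)(C)C)[C@H]1C(OC)OC | intermediate
18 | 2-[(tert-butyldiphenylsilyloxy)methyl]-3-(dimethoxymethyl)-4-isopropylcyclohexan-1-one (2,3-trans, 3,4-cis) | CC(C)[C@H]1CCC(=O)[C@H](CO[Si](c2ccccc2)(c2ccccc2)C(C)(C)C)[C@H]1C(OC)OC | intermediate
19 | 2-[(tert-butyldiphenylsilyloxy)methyl]-6-isopropyl-3-oxocyclohexane-1-carbaldehyde (1,2-trans, 1,6-cis) | CC(C)[C@H]1CCC(=O)[C@H](CO[Si](c2ccccc2)(c2ccccc2)C(C)(C)C)[C@H]1C=O | intermediate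
20 | tert-butyl[(6-ethenyl-5-isopropyl-2-methylidenecyclohexyl)methoxy]diphenylsilane (1,6-trans, 5,6-cis) | CC(C)[C@H]1CCC(=C)[C@H](CO[Si](c2ccccc2)(c2ccccc2)C(C)(C)C)[C@H]1C=C | intermediate
21 | (6-ethenyl-5-isopropyl-2-methylidenecyclohexyl)methanol (1,6-trans, 5,6-cis) | CC(C)[C@H]1CCC(=C)[C@H](CO)[C@H]1C=C | intermediate
22 | (5-ethenyl-6-isopropyl-1-oxaspiro[2.5]octan-4-yl)methanol (oxirane O cis to CH2OH; 4,5-trans, 5,6-cis) | CC(C)[C@H]1CC[C@@]2(CO2)[C@H](CO)[C@H]1C=C | intermediate
23 | 2-bromoprop-2-en-1-ol | OCC(Br)=C | starting material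
24 | [(2-bromoprop-2-en-1-yl)oxy]tri(propan-2-yl)silane | C=C(Br)CO[Si](C(C)C)(C(C)C)C(C)C | intermediate
25 | (E)-tert-butyldimethyl{[3-(4,4,5,5-tetramethyl-1,3,2-dioxaborolan-2-yl)prop-2-en-1-yl]oxy}silane | CC(C)(C)[Si](C)(C)OC/C=C/B1OC(C)(C)C(C)(C)O1 | starting material
26 | (E)-5-(tert-butyldimethylsilyloxy)-2-{[tri(propan-2-yl)silyloxy]methyl}penta-1,3-diene | CC(C)(C)[Si](C)(C)OC/C=C/C(=C)CO[Si](C(C)C)(C(C)C)C(C)C | intermediate
27 | (S)-4-benzyl-1,3-oxazolidin-2-one | O=C1N[C@@H](Cc2ccccc2)CO1 | starting material
28 | (S)-3-acryloyl-4-benzyl-1,3-oxazolidin-2-one | C=CC(=O)N1[C@@H](Cc2ccccc2)COC1=O | intermediate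
29 | (S)-4-benzyl-3-{[cis-2-[(tert-butyldimethylsilyloxy)methyl]-4-{[tri(propan-2-yl)silyloxy]methyl}cyclohex-3-en-1-yl]carbonyl}-1,3-oxazolidin-2-one | CC(C)(C)[Si](C)(C)OC[C@H]1C=C(CO[Si](C(C)C)(C(C)C)C(C)C)CC[C@H]1C(=O)N1[C@@H](Cc2ccccc2)COC1=O | intermediate
30 | methyl cis-2-[(tert-butyldimethylsilyloxy)methyl]-4-{[tri(propan-2-yl)silyloxy]methyl}cyclohex-3-ene-1-carboxylate | CC(C)(C)[Si](C)(C)OC[C@H]1C=C(CO[Si](C(C)C)(C(C)C)C(C)C)CC[C@H]1C(=O)OC | intermediate
31 | 2-{cis-2-[(tert-butyldimethylsilyloxy)methyl]-4-{[tri(propan-2-yl)silyloxy]methyl}cyclohex-3-en-1-yl}propan-2-ol | CC(C)(C)[Si](C)(C)OC[C@H]1C=C(CO[Si](C(C)C)(C(C)C)C(C)C)CC[C@H]1C(C)(C)O | intermediate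
32 | tert-butyldimethyl{[cis-6-(prop-1-en-2-yl)-3-{[tri(propan-2-yl)silyloxy]methyl}cyclohex-2-en-1-yl]methoxy}silane | CC(C)(C)[Si](C)(C)OC[C@H]1C=C(CO[Si](C(C)C)(C(C)C)C(C)C)CC[C@H]1C(C)=C | intermediate
33 | tert-butyldimethyl{[cis-6-isopropyl-3-{[tri(propan-2-yl)silyloxy]methyl}cyclohex-2-en-1-yl]methoxy}silane | CC(C)(C)[Si](C)(C)OC[C@H]1C=C(CO[Si](C(C)C)(C(C)C)C(C)C)CC[C@H]1C(C)C | intermediate
34 | [cis-6-isopropyl-3-{[tri(propan-2-yl)silyloxy]methyl}cyclohex-2-en-1-yl]methanol | OC[C@H]1C=C(CO[Si](C(C)C)(C(C)C)C(C)C)CC[C@H]1C(C)C | intermediate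
35 | cis-6-isopropyl-3-{[tri(propan-2-yl)silyloxy]methyl}cyclohex-2-ene-1-carbaldehyde | O=C[C@H]1C=C(CO[Si](C(C)C)(C(C)C)C(C)C)CC[C@H]1C(C)C | intermediate
36 | {[cis-3-ethenyl-4-isopropylcyclohex-1-en-1-yl]methoxy}tri(propan-2-yl)silane | C=C[C@H]1C=C(CO[Si](C(C)C)(C(C)C)C(C)C)CC[C@H]1C(C)C | intermediate
37 | methyl 2-(hydroxymethyl)acrylate | C=C(CO)C(=O)OC | starting material
38 | methyl 2-[(tert-butyldimethylsilyloxy)methyl]acrylate | C=C(CO[Si](C)(C)C(C)(C)C)C(=O)OC | intermediate
39 | methyl (E)-2-[(tert-butyldimethylsilyloxy)methyl]-3-[(1R,6S)-6-isopropyl-3-{[tri(propan-2-yl)silyloxy]methyl}cyclohex-2-en-1-yl]acrylate | COC(=O)/C(=C/[C@H]1C=C(CO[Si](C(C)C)(C(C)C)C(C)C)CC[C@H]1C(C)C)CO[Si](C)(C)C(C)(C)C | intermediate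
40 | (E)-2-[(tert-butyldimethylsilyloxy)methyl]-3-[(1R,6S)-6-isopropyl-3-{[tri(propan-2-yl)silyloxy]methyl}cyclohex-2-en-1-yl]acrylic acid | OC(=O)/C(=C/[C@H]1C=C(CO[Si](C(C)C)(C(C)C)C(C)C)CC[C@H]1C(C)C)CO[Si](C)(C)C(C)(C)C | intermediate
41 | [3-ethenyl-1-hydroxy-2-(hydroxymethyl)-4-isopropylcyclohexyl]methyl ester of 40 (4-OH α, 4a-CH2OH α, 8a-ethenyl β, 1-isopropyl β) | CC(C)[C@H]1CC[C@@](O)(COC(=O)/C(=C/[C@H]2C=C(CO[Si](C(C)C)(C(C)C)C(C)C)CC[C@H]2C(C)C)CO[Si](C)(C)C(C)(C)C)[C@H](CO)[C@H]1C=C | intermediate
42 | C9 aldehyde of 41 (not isolated) | CC(C)[C@H]1CC[C@@](O)(COC(=O)/C(=C/[C@H]2C=C(CO[Si](C(C)C)(C(C)C)C(C)C)CC[C@H]2C(C)C)CO[Si](C)(C)C(C)(C)C)[C@H](C=O)[C@H]1C=C | intermediate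
43 | C9 carboxylic acid of 41 | CC(C)[C@H]1CC[C@@](O)(COC(=O)/C(=C/[C@H]2C=C(CO[Si](C(C)C)(C(C)C)C(C)C)CC[C@H]2C(C)C)CO[Si](C)(C)C(C)(C)C)[C@H](C(=O)O)[C@H]1C=C | intermediate
44 | 2-(bromomethyl)acrylic acid | C=C(CBr)C(=O)O | starting material
45 | 2-(trimethylsilyl)ethyl 2-(bromomethyl)acrylate | C=C(CBr)C(=O)OCC[Si](C)(C)C | intermediate
46 | 2-{[2-(trimethylsilyl)ethoxy]carbonyl}prop-2-en-1-yl ester of acid 43 | CC(C)[C@H]1CC[C@@](O)(COC(=O)/C(=C/[C@H]2C=C(CO[Si](C(C)C)(C(C)C)C(C)C)CC[C@H]2C(C)C)CO[Si](C)(C)C(C)(C)C)[C@H](C(=O)OCC(=C)C(=O)OCC[Si](C)(C)C)[C@H]1C=C | intermediate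
47 | target as TIPS ether (ring CH2O), TBS ether (acrylate CH2O) and 2-(trimethylsilyl)ethyl ester (C12) | CC(C)[C@H]1CC[C@@](O)(COC(=O)/C(=C/[C@H]2C=C(CO[Si](C(C)C)(C(C)C)C(C)C)CC[C@H]2C(C)C)CO[Si](C)(C)C(C)(C)C)[C@@H]2C(=O)OCC(C(=O)OCC[Si](C)(C)C)=C[C@@H]12 | intermediate
48 | CNP0361406.11 | CC(C)[C@H]1CC[C@@](O)(COC(=O)/C(=C/[C@H]2C=C(CO)CC[C@H]2C(C)C)CO)[C@@H]2C(=O)OCC(C(=O)O)=C[C@@H]12 | target

## Step count and least certain steps

Total: 38 steps. Longest linear sequence: 22 steps (steps 2 to 18, then 33, 34, 36, 37 and 38).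

**Step 4 (key step).** The thermal cycloaddition may be slow, and polymerisation of the diene or hydrolysis of its silyl enol ether can then outrun it; the acetal face control itself is not in doubt. Fallback, from 6 back to 8: the more reactive trans-1-methoxy-3-(trimethylsilyloxy)buta-1,3-diene is added to 6 to give the methoxy silyl enol ether adduct F1. Dilute acid converts it to the enone lactone F2. Rhodium-catalysed 1,4-hydrosilylation (Et3SiH, RhCl(PPh3)3), a neutral reaction that leaves the acidic C1–H alone, gives the triethylsilyl enol ether F3 with the same C3=C4 position as 7. Bromination as in step 5 then gives 8.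

**Step 33.** Attack of the hindered acrylate carboxylate at the neopentyl-type C14 may be slow, so that the C9 hydroxyl opens the epoxide intramolecularly to a tetrahydrofuran. Fallback, from 22 back to 47:
- KOH in DMSO/H2O opens the epoxide at C14 to the triol F8.
- 2,2-Dimethoxypropane with PPTS protects the 1,2-diol as the acetonide alcohol F9.
- TEMPO/PhI(OAc)2 gives the acetonide acid F10.
- Alkylation with 45 gives the diene ester F11, and ring-closing metathesis the bicyclic acetonide lactone F12.
- Aqueous acetic acid frees the diol F13.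
- The primary hydroxyl of F13 is esterified at once with 40 (2,4,6-trichlorobenzoyl chloride, Et3N, then DMAP) to give 47.

This order exposes a free C14 hydroxyl beside the C9 lactone, which is why it is only the fallback.

**Step 8 (and likewise step 25).** Elimination may run toward the ring C–H and give the tetrasubstituted isopropylidene isomer, which lowers the yield and would cost the C1 configuration if it were hydrogenated. Fallback, from 10 back to 12: Me(MeO)NH·HCl with iPrMgCl gives the Weinreb amide F4, MeMgBr the methyl ketone F5, and the non-basic Tebbe reagent Cp2Ti(μ-Cl)(μ-CH2)AlMe2 methylenates F5 to 12 without epimerising C1.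

**Step 31.** The vinyl group sits on a doubly allylic, branched carbon and the partner is 1,1-disubstituted, so productive cross-metathesis may be slow and alkene migration or homodimerisation may compete. Fallback, from 35 back to 39: methyl 3-(tert-butyldimethylsilyloxy)propanoate F6 (from methyl 3-hydroxypropanoate and TBSCl) is deprotonated with LiN(iPr)2 at −78 °C and added to 35 to give the aldol adduct F7. Mesylation and elimination with DBU (E1cB) give 39 with the ester trans to the ring.

**Step 37.** Closure of a seven-membered ring onto an electron-poor 1,1-disubstituted alkene may be slower than oligomerisation through the vinyl group. Fallback, from 43 back to 47: cross-metathesis of the C13 vinyl group of 43 with an excess of 45 gives the (Z)-bromomethyl acrylate acid F14. KHCO3 in dilute DMF then closes ring B by intramolecular carboxylate alkylation (O10–C11 bond) to 47.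

## Further compounds

F1 | step 4 | methoxy silyl enol ether adduct of 6 with trans-1-methoxy-3-(trimethylsilyloxy)buta-1,3-diene | O=C1O[C@@H](O[C@@H]3C[C@H](C)CC[C@H]3C(C)C)[C@@H]2CC(O[Si](C)(C)C)=CC(OC)[C@H]12
F2 | step 4 | (3R,3aR,7aS)-3-menthyloxy-3a,4-dihydro-2-benzofuran-1,5(3H,7aH)-dione (enone lactone) | O=C1O[C@@H](O[C@@H]3C[C@H](C)CC[C@H]3C(C)C)[C@@H]2CC(=O)C=C[C@H]12
F3 | step 4 | triethylsilyl enol ether analogue of 7 | O=C1O[C@@H](O[C@@H]3C[C@H](C)CC[C@H]3C(C)C)[C@@H]2CC(O[Si](CC)(CC)CC)=CC[C@H]12
F4 | step 8 | Weinreb amide of acid 9 (N-methoxy-N-methyl amide, 1,2-cis) | CON(C)C(=O)[C@H]1CC(Br)C(OC)(OC)C[C@H]1C(OC)OC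
F5 | step 8 | 1-[5-bromo-2-(dimethoxymethyl)-4,4-dimethoxycyclohexyl]ethan-1-one (1,2-cis) | CC(=O)[C@H]1CC(Br)C(OC)(OC)C[C@H]1C(OC)OC
F6 | step 31 | methyl 3-(tert-butyldimethylsilyloxy)propanoate | COC(=O)CCO[Si](C)(C)C(C)(C)C
F7 | step 31 | aldol adduct of F6 with 35 (β-hydroxy ester, carbinol and α-centre as mixtures) | COC(=O)C(CO[Si](C)(C)C(C)(C)C)C(O)[C@H]1C=C(CO[Si](C(C)C)(C(C)C)C(C)C)CC[C@H]1C(C)C
F8 | step 33 | 3-ethenyl-1,2-bis(hydroxymethyl)-4-isopropylcyclohexan-1-ol (triol from 22) | CC(C)[C@H]1CC[C@@](O)(CO)[C@H](CO)[C@H]1C=C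
F9 | step 33 | acetonide alcohol (C4/C14 dioxolane, free C9 hydroxyl) | CC(C)[C@H]1CC[C@@]2(COC(C)(C)O2)[C@H](CO)[C@H]1C=C
F10 | step 33 | acetonide acid (C9 carboxylic acid) | CC(C)[C@H]1CC[C@@]2(COC(C)(C)O2)[C@H](C(=O)O)[C@H]1C=C
F11 | step 33 | acetonide diene ester (C9 ester with the acrylate of 45) | CC(C)[C@H]1CC[C@@]2(COC(C)(C)O2)[C@H](C(=O)OCC(=C)C(=O)OCC[Si](C)(C)C)[C@H]1C=C
F12 | step 33 | bicyclic acetonide lactone (rings A and B, 2-(trimethylsilyl)ethyl ester) | CC(C)[C@H]1CC[C@@]3(COC(C)(C)O3)[C@@H]2C(=O)OCC(C(=O)OCC[Si](C)(C)C)=C[C@@H]12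
F13 | step 33 | right-half diol, 2-(trimethylsilyl)ethyl ester | CC(C)[C@H]1CC[C@@](O)(CO)[C@@H]2C(=O)OCC(C(=O)OCC[Si](C)(C)C)=C[C@@H]12
F14 | step 37 | (Z)-bromomethyl acrylate acid from cross-metathesis of 43 with 45 | CC(C)[C@H]1CC[C@@](O)(COC(=O)/C(=C/[C@H]2C=C(CO[Si](C(C)C)(C(C)C)C(C)C)CC[C@H]2C(C)C)CO[Si](C)(C)C(C)(C)C)[C@H](C(=O)O)[C@H]1/C=C(\CBr)C(=O)OCC[Si](C)(C)C
A1 | alternative 1 | cis-2-[(4-methoxybenzyloxy)methyl]-4-[(tert-butyldimethylsilyloxy)methyl]cyclohex-3-ene-1-carboxylic acid | COc1ccc(COC[C@H]2C=C(CO[Si](C)(C)C(C)(C)C)CC[C@H]2C(=O)O)cc1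
A2 | alternative 2 | rings A and B with allyl ester and C4/C14 acetonide | CC(C)[C@H]1CC[C@@]3(COC(C)(C)O3)[C@@H]2C(=O)OCC(C(=O)OCC=C)=C[C@@H]12
A3 | alternative 2 | allyl 2-(diethoxyphosphoryl)acrylate | C=C(C(=O)OCC=C)P(=O)(OCC)OCC
A4 | alternative 3 | target as bis(tert-butyldimethylsilyl) ether and 2-(trimethylsilyl)ethyl ester | CC(C)[C@H]1CC[C@@](O)(COC(=O)/C(=C/[C@H]3C=C(CO[Si](C)(C)C(C)(C)C)CC[C@H]3C(C)C)CO[Si](C)(C)C(C)(C)C)[C@@H]2C(=O)OCC(C(=O)OCC[Si](C)(C)C)=C[C@@H]12
A5 | alternative 3 | left alkenyl iodide (iodine trans to the ring across the C=C) | I/C(=C/[C@H]1C=C(CO[Si](C)(C)C(C)(C)C)CC[C@H]1C(C)C)CO[Si](C)(C)C(C)(C)C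
A6 | alternative 3 | right-half diol, 2-(trimethylsilyl)ethyl ester | CC(C)[C@H]1CC[C@@](O)(CO)[C@@H]2C(=O)OCC(C(=O)OCC[Si](C)(C)C)=C[C@@H]12
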